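## Retrosynthetic overview

- The chain is numbered C1 (styryl carbon on ring A) to C7 (benzylic carbon on ring B). The strategy rests on the enolized C3–C4–C5 1,3-diketone, which lies between an unsaturated arm (C1=C2, ring A) and a saturated arm (C6–C7, ring B).
- After removal of two phenolic TBS ethers, the key cut is C4–C5. It gives a C1–C4 feruloylacetic acid (a β-keto acid with a sacrificial carboxyl on C4) as nucleophile and a C5–C7 dihydroferuloyl imidazolide as acyl donor. They are joined by a magnesium-mediated decarboxylative Claisen condensation modelled on curcuminoid biosynthesis.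
- The keto acid comes from ferulic acid by a C3–C4 Claisen condensation with tert-butyl acetate, followed by acidolysis. The imidazolide comes from dihydroferulic acid and carbonyldiimidazole.
- No ring is formed, because rings A and B are bought fully substituted. Each arm brings its own oxidation level, so no selective reduction of a dienone is needed.

Key step: step 6

Assumption: the 1,3-diketone tautomers interconvert freely. The drawn C3 enol (Z, hydrogen-bonded, conjugated with the styryl arm) is taken as the form in which 16 and 17 are obtained, so no step has to set it.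

## Route

Step 1
Reactants: 1 ferulic acid
Product: 3 (E)-3-[4-(tert-butyldimethylsilyloxy)-3-methoxyphenyl]prop-2-enoic acid, via bis-silylated ferulic acid 2 (not isolated)
Conditions: TBSCl (2.4 equiv), imidazole (5 equiv), DMF, rt; crude 2 then AcOH–THF–H2O (3:1:1), rt
Reagents that add atoms: tert-butyldimethylsilyl chloride (TBSCl), CC(C)(C)[Si](C)(C)Cl
Why: Imidazole-promoted silylation caps the phenol and the carboxyl group alike, and the silyl ester, far more labile than the aryl silyl ether, is then hydrolysed selectively by aqueous acetic acid while the E alkene stays untouched.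

Step 2
Reactants: 3 O-TBS ferulic acid; 4 1,1'-carbonyldiimidazole; 5 tert-butyl acetate
Product: 8 tert-butyl (E)-5-[4-(tert-butyldimethylsilyloxy)-3-methoxyphenyl]-3-oxopent-4-enoate, via feruloyl imidazolide 6 (not isolated), via lithium tert-butyl acetate enolate 7 (not isolated)
Conditions: 3, 4 (1.05 equiv), THF, rt, 1 h; separately 5 (3.6 equiv), commercial LiN(iPr)2 (3.6 equiv), THF, −78 °C; add the solution of 6, −78 °C, 1 h; cold 1 M HCl quench
Reagents that add atoms: tert-butyl acetate (5), CC(=O)OC(C)(C)C
Why: Crossed Claisen condensation of an ester enolate with an acyl imidazolide: at −78 °C the hard lithium enolate attacks the acyl carbon rather than C1, imidazolide leaves, and the surplus enolate (which also covers the N–H of the liberated imidazole) deprotonates the β-keto ester at once, which blocks a second addition.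

Step 3
Reactants: 9 dihydroferulic acid
Product: 11 3-[4-(tert-butyldimethylsilyloxy)-3-methoxyphenyl]propanoic acid, via bis-silylated dihydroferulic acid 10 (not isolated)
Conditions: TBSCl (2.4 equiv), imidazole (5 equiv), DMF, rt; crude 10 then AcOH–THF–H2O (3:1:1), rt
Reagents that add atoms: tert-butyldimethylsilyl chloride (TBSCl), CC(C)(C)[Si](C)(C)Cl
Why: The same imidazole-promoted silylation and selective silyl ester hydrolysis as in step 1, applied to the saturated acid.

Step 4
Reactants: 11 O-TBS dihydroferulic acid; 4 1,1'-carbonyldiimidazole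
Product: 12 1-{3-[4-(tert-butyldimethylsilyloxy)-3-methoxyphenyl]propanoyl}imidazole
Conditions: 4 (0.98 equiv), CH2Cl2, rt, 2 h; brief ice-water wash, Na2SO4, concentrate
Reagents that add atoms: 1,1'-carbonyldiimidazole (4), O=C(n1ccnc1)n1ccnc1
Why: Carboxyl activation by carbonyldiimidazole runs through the acyl imidazole-1-carboxylate, which collapses with loss of CO2 to the acyl imidazolide, and the slight deficit of 4 plus the cold wash ensure that no carbonyldiimidazole reaches the keto acid of step 6, which it would activate towards self-condensation.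

Step 5
Reactants: 8 tert-butyl β-keto ester
Product: 13 (E)-5-[4-(tert-butyldimethylsilyloxy)-3-methoxyphenyl]-3-oxopent-4-enoic acid
Conditions: TFA–CH2Cl2 (1:3), 0 °C, 1–2 h; concentrate below 15 °C with toluene chase, triturate with cold pentane; use at once
Reagents that add atoms: none
Why: Acidolysis of a tert-butyl ester by alkyl–oxygen cleavage (loss of isobutene) needs neither water nor base, aryl TBS ethers withstand cold TFA, and working at or below 15 °C holds back the thermal decarboxylation of the β-keto acid.

Step 6
Reactants: 13 silyl-protected feruloyl diketide acid; 12 silyl-protected dihydroferuloyl imidazolide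
Product: 16 (4Z,6E)-1,7-bis[4-(tert-butyldimethylsilyloxy)-3-methoxyphenyl]-5-hydroxyhepta-4,6-dien-3-one, via magnesium enolate carboxylate chelate 14 (not isolated), via C4-acylated keto acid 15 (not isolated)
Conditions: 13 (1.3 equiv), anhydrous MgCl2 (1.5 equiv), Et3N (3.2 equiv), MeCN, 0 °C, 45 min; then 12 (1.0 equiv) in THF, 0 °C → rt, 16 h; cold 1 M HCl wash
Reagents that add atoms: none
Why: MgCl2 and Et3N should turn keto acid 13 into the six-membered magnesium enolate carboxylate chelate 14, in which CO2 cannot depart because that would expel a dianion, and whose only nucleophilic carbon is C4 because the other flank of the C3 ketone is the C1=C2 alkene with no enolizable hydrogen. C4 attacks the magnesium-activated carbonyl of imidazolide 12, imidazole leaves and the C4–C5 bond is made, giving tricarbonyl carboxylate 15, which now has two ketones to accept the electron pair, so it sheds CO2 in the flask or at the latest on the acid wash and is protonated to the chelated enol 16. The step is a decarboxylative Claisen condensation whose closest established type is the Masamune–Brooks acylation of magnesium malonate half esters by acyl imidazolides, and its nucleophile is the same kind of magnesium β-keto carboxylate chelate that MeOMgOCO2Me (magnesium methyl carbonate) makes from ketones. No ring is closed and no stereocentre is created: the E geometry of C1=C2 is carried through untouched and the Z enol geometry follows from the intramolecular hydrogen bond. The selectivity needed is C- over O-acylation and acylation before decarboxylation: chelation ties both oxygens to magnesium and leaves carbon free, any enol ester or mixed anhydride that forms is itself an acyl donor that imidazole returns to 12, and only the C-acylated adduct is drained irreversibly by loss of CO2. Keeping 13 in slight excess over 12 should prevent a second acylation of the product diketonate.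

Step 7
Reactants: 16 bis-TBS dihydrocurcumin
Product: 17 (4Z,6E)-5-hydroxy-1,7-bis(4-hydroxy-3-methoxyphenyl)hepta-4,6-dien-3-one (target)
Conditions: Et3N·3HF (3 equiv), THF, 0 °C → rt; EtOAc, water and brine wash
Reagents that add atoms: none
Why: Fluoride-driven cleavage of the two aryl silyl ethers by the slightly acidic Et3N·3HF never exposes phenoxide or diketonate to a basic medium, so the retro-Claisen and retro-aldol breakdown typical of curcuminoids in base is avoided.

## Compound list

IUPAC locants in the names of 16 and 17 run opposite to the C1–C7 numbering used in the text.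

1 | ferulic acid, (E)-3-(4-hydroxy-3-methoxyphenyl)prop-2-enoic acid | COc1cc(/C=C/C(=O)O)ccc1O | starting material
2 | tert-butyldimethylsilyl (E)-3-[4-(tert-butyldimethylsilyloxy)-3-methoxyphenyl]prop-2-enoate | COc1cc(/C=C/C(=O)O[Si](C)(C)C(C)(C)C)ccc1O[Si](C)(C)C(C)(C)C | intermediate
3 | (E)-3-[4-(tert-butyldimethylsilyloxy)-3-methoxyphenyl]prop-2-enoic acid | COc1cc(/C=C/C(=O)O)ccc1O[Si](C)(C)C(C)(C)C | intermediate
4 | 1,1'-carbonyldiimidazole | O=C(n1ccnc1)n1ccnc1 | starting material
5 | tert-butyl acetate | CC(=O)OC(C)(C)C | starting material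
6 | 1-{(E)-3-[4-(tert-butyldimethylsilyloxy)-3-methoxyphenyl]prop-2-enoyl}imidazole | COc1cc(/C=C/C(=O)n2ccnc2)ccc1O[Si](C)(C)C(C)(C)C | intermediate
7 | lithium enolate of tert-butyl acetate, LiCH2CO2tBu | [Li+].C=C([O-])OC(C)(C)C | intermediate
8 | tert-butyl (E)-5-[4-(tert-butyldimethylsilyloxy)-3-methoxyphenyl]-3-oxopent-4-enoate | COc1cc(/C=C/C(=O)CC(=O)OC(C)(C)C)ccc1O[Si](C)(C)C(C)(C)C | intermediate
9 | dihydroferulic acid, 3-(4-hydroxy-3-methoxyphenyl)propanoic acid | COc1cc(CCC(=O)O)ccc1O | starting material
10 | tert-butyldimethylsilyl 3-[4-(tert-butyldimethylsilyloxy)-3-methoxyphenyl]propanoate | COc1cc(CCC(=O)O[Si](C)(C)C(C)(C)C)ccc1O[Si](C)(C)C(C)(C)C | intermediate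
11 | 3-[4-(tert-butyldimethylsilyloxy)-3-methoxyphenyl]propanoic acid | COc1cc(CCC(=O)O)ccc1O[Si](C)(C)C(C)(C)C | intermediate
12 | 1-{3-[4-(tert-butyldimethylsilyloxy)-3-methoxyphenyl]propanoyl}imidazole | COc1cc(CCC(=O)n2ccnc2)ccc1O[Si](C)(C)C(C)(C)C | intermediate
13 | (E)-5-[4-(tert-butyldimethylsilyloxy)-3-methoxyphenyl]-3-oxopent-4-enoic acid | COc1cc(/C=C/C(=O)CC(=O)O)ccc1O[Si](C)(C)C(C)(C)C | intermediate
14 | magnesium (2Z,4E)-5-[4-(tert-butyldimethylsilyloxy)-3-methoxyphenyl]-3-oxidopenta-2,4-dienoate (chelate) | COc1cc(/C=C/C([O-])=C/C(=O)[O-])ccc1O[Si](C)(C)C(C)(C)C.[Mg+2] | intermediate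
15 | (E)-2-{3-[4-(tert-butyldimethylsilyloxy)-3-methoxyphenyl]propanoyl}-5-[4-(tert-butyldimethylsilyloxy)-3-methoxyphenyl]-3-oxopent-4-enoic acid (formed as its magnesium salt, drawn as the free acid; the C4 centre is labile and undefined) | COc1cc(/C=C/C(=O)C(C(=O)O)C(=O)CCc2ccc(O[Si](C)(C)C(C)(C)C)c(OC)c2)ccc1O[Si](C)(C)C(C)(C)C | intermediate
16 | (4Z,6E)-1,7-bis[4-(tert-butyldimethylsilyloxy)-3-methoxyphenyl]-5-hydroxyhepta-4,6-dien-3-one | COc1cc(/C=C/C(O)=C/C(=O)CCc2ccc(O[Si](C)(C)C(C)(C)C)c(OC)c2)ccc1O[Si](C)(C)C(C)(C)C | intermediate
17 | (4Z,6E)-5-hydroxy-1,7-bis(4-hydroxy-3-methoxyphenyl)hepta-4,6-dien-3-one (dihydrocurcumin, CID5372374) | COc1cc(/C=C/C(O)=C/C(=O)CCc2ccc(O)c(OC)c2)ccc1O | target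

## Step count and risks

Total step count: 7.
Longest linear sequence: 5 steps (1, 2, 5, 6, 7, from ferulic acid).

### Risk 1: step 6

- **What may go wrong:** The keto acid may lose CO2 before chelation is complete. The carboxylate rather than C4 may take the acyl group, which would start acyl exchange and self-condensation of the keto acid. Attack of the stabilized enolate on the imidazolide may also be too slow to compete with these processes.
- **Fallback:** It forms the same C4–C5 bond but keeps the carboxyl masked as its tert-butyl ester during acylation. It sets out from 8 and 11 and returns at 16.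
- Acid 11 is treated with (COCl)2 and catalytic DMF in CH2Cl2 at 0 °C to give 3-[4-(tert-butyldimethylsilyloxy)-3-methoxyphenyl]propanoyl chloride F1.
- β-Keto ester 8 is soft-enolized with MgCl2 and pyridine in CH2Cl2 at 0 °C and C-acylated by the acid chloride, a well-established acylation of β-keto esters. This gives tert-butyl (E)-2-{3-[4-(tert-butyldimethylsilyloxy)-3-methoxyphenyl]propanoyl}-5-[4-(tert-butyldimethylsilyloxy)-3-methoxyphenyl]-3-oxopent-4-enoate F2.
- TFA in CH2Cl2 (0 °C → rt) then removes the tert-butyl group. The resulting acid 15 should decarboxylate spontaneously to 16.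

### Risk 2: step 5

- **What may go wrong:** The free β-keto acid may decarboxylate during acidolysis and concentration. The aryl silyl ether may erode, or the liberated cation may tert-butylate ring A.
- **Fallback:** It builds the keto acid with no ester acidolysis at all. It sets out from 3 and returns at 13.
- Acid 3 is converted with (COCl)2 and catalytic DMF in CH2Cl2 at 0 °C into (E)-3-[4-(tert-butyldimethylsilyloxy)-3-methoxyphenyl]prop-2-enoyl chloride F3.
- Bis(trimethylsilyl) malonate, Et3N and LiBr in MeCN (0 °C → rt) are acylated by it to bis(trimethylsilyl) 2-{(E)-3-[4-(tert-butyldimethylsilyloxy)-3-methoxyphenyl]prop-2-enoyl}propanedioate F4.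
- Cold water hydrolyses both trimethylsilyl esters to 2-{(E)-3-[4-(tert-butyldimethylsilyloxy)-3-methoxyphenyl]prop-2-enoyl}propanedioic acid F5.
- This diacid should lose one CO2 at or below room temperature to give 13, which is extracted cold and used at once.

### Risk 3: step 2

- **What may go wrong:** The lithium enolate may add in conjugate fashion to the cinnamoyl system. It may add a second time to the new ketone if deprotonation lags. The excess strong base may also attack the aryl silyl ether.
- **Fallback:** It replaces the strong-base Claisen condensation by an acylketene route. It sets out from 3 and returns at 8.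
- Acid 3 is coupled with Meldrum's acid (DCC, DMAP, CH2Cl2, 0 °C → rt, dilute acid wash). This gives 5-{(E)-3-[4-(tert-butyldimethylsilyloxy)-3-methoxyphenyl]-1-hydroxyprop-2-enylidene}-2,2-dimethyl-1,3-dioxane-4,6-dione F6.
- Heating with tert-butanol in toluene at 80–90 °C causes cycloreversion to the acylketene, which the alcohol traps to give 8.

## Further compounds

F1 | step 6 | 3-[4-(tert-butyldimethylsilyloxy)-3-methoxyphenyl]propanoyl chloride | COc1cc(CCC(=O)Cl)ccc1O[Si](C)(C)C(C)(C)C
F2 | step 6 | tert-butyl (E)-2-{3-[4-(tert-butyldimethylsilyloxy)-3-methoxyphenyl]propanoyl}-5-[4-(tert-butyldimethylsilyloxy)-3-methoxyphenyl]-3-oxopent-4-enoate | COc1cc(/C=C/C(=O)C(C(=O)OC(C)(C)C)C(=O)CCc2ccc(O[Si](C)(C)C(C)(C)C)c(OC)c2)ccc1O[Si](C)(C)C(C)(C)C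
F3 | step 5 | (E)-3-[4-(tert-butyldimethylsilyloxy)-3-methoxyphenyl]prop-2-enoyl chloride | COc1cc(/C=C/C(=O)Cl)ccc1O[Si](C)(C)C(C)(C)C
F4 | step 5 | bis(trimethylsilyl) 2-{(E)-3-[4-(tert-butyldimethylsilyloxy)-3-methoxyphenyl]prop-2-enoyl}propanedioate | COc1cc(/C=C/C(=O)C(C(=O)O[Si](C)(C)C)C(=O)O[Si](C)(C)C)ccc1O[Si](C)(C)C(C)(C)C
F5 | step 5 | 2-{(E)-3-[4-(tert-butyldimethylsilyloxy)-3-methoxyphenyl]prop-2-enoyl}propanedioic acid | COc1cc(/C=C/C(=O)C(C(=O)O)C(=O)O)ccc1O[Si](C)(C)C(C)(C)C
F6 | step 2 | 5-{(E)-3-[4-(tert-butyldimethylsilyloxy)-3-methoxyphenyl]-1-hydroxyprop-2-enylidene}-2,2-dimethyl-1,3-dioxane-4,6-dione | COc1cc(/C=C/C(O)=C2C(=O)OC(C)(C)OC2=O)ccc1O[Si](C)(C)C(C)(C)C
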